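**Retrosynthetic overview**
1. Target ⇐ O-demethylation of its methyl ether ⇐ Sandmeyer bromination of a 2-aminophenyl ether ⇐ nitro reduction ⇐ SNAr of 3,4,6-tribromo-2-methoxyphenol on 1-fluoro-2-nitrobenzene (ring B is bought intact).
2. 3,4,6-Tribromo-2-methoxyphenol ⇐ ortho/para dibromination of 3-bromo-2-methoxyphenol; its 3-Br (meta to OH) cannot be placed by electrophilic substitution, so ring A is built from acyclic pieces.
3. 3-Bromo-2-methoxyphenol ⇐ aromatisation of 3-bromo-2-methoxycyclohex-2-enone ⇐ deoxybromination of 2-methoxycyclohexane-1,3-dione.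
4. Dione ⇐ intramolecular Claisen of methyl 6-methoxy-5-oxohexanoate ⇐ Krapcho ⇐ intermolecular Michael addition of methyl 4-methoxyacetoacetate to methyl acrylate (key C–C bond joining the two acyclic fragments).
5. Ring order: ring A is closed in step 3 and aromatised in step 5; ring B is never constructed and is attached as a finished benzene ring in step 7.

Assumption: the target has no stereocentre and is achiral, so "single enantiomer" is met by the compound itself; the two transient stereocentres formed on the way are racemic and are destroyed later.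

**Route**

Step 1
Reactants: 1 methyl 4-methoxy-3-oxobutanoate (1.2 equiv); 2 methyl acrylate
Product: 3 dimethyl 2-(2-methoxyacetyl)pentanedioate (racemic)
Conditions: NaOMe (0.1 equiv), MeOH, 0 °C to rt
Reagents that add atoms: none
Why: Base-catalysed Michael addition in which only the doubly activated C2–H of the β-keto ester is deprotonated by catalytic methoxide, so the C–C bond forms there and not at the methoxymethyl carbon (same pattern as acetoacetate plus acrylate); the new stereocentre is racemic and is erased in step 2.

Step 2
Reactants: 3 dimethyl 2-(2-methoxyacetyl)pentanedioate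
Product: 4 methyl 6-methoxy-5-oxohexanoate
Conditions: LiCl, H2O, DMSO, 150 °C
Reagents that add atoms: none
Why: Krapcho dealkoxycarbonylation, in which chloride dealkylates the β-keto ester and the resulting β-keto carboxylate loses CO2, while the unactivated terminal ester is retained.

Step 3
Reactants: 4 methyl 6-methoxy-5-oxohexanoate
Product: 5 2-methoxycyclohexane-1,3-dione (exists largely as the enol 3-hydroxy-2-methoxycyclohex-2-en-1-one)
Conditions: KOtBu (2.2 equiv), THF, 0 °C to reflux; then 2 M HCl
Reagents that add atoms: none
Why: Intramolecular Claisen (Dieckmann-type) condensation in which only the methoxymethyl α-carbon can reach the ester through a six-membered ring (the other α-carbon would give a four-membered ring), driven by irreversible deprotonation of the 1,3-dione, as in the classical 5-oxohexanoate to dihydroresorcinol closure.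

Step 4
Reactants: 5 2-methoxycyclohexane-1,3-dione
Product: 6 3-bromo-2-methoxycyclohex-2-en-1-one
Conditions: Ph3PBr2 (1.1 equiv), Et3N (1.2 equiv), CH2Cl2, 0 °C to rt
Reagents that add atoms: dibromotriphenylphosphorane, BrP(Br)(c1ccccc1)(c1ccccc1)c1ccccc1
Why: Deoxybromination of an enolised 1,3-dione to a β-bromo enone (O-phosphonium activation, then bromide addition–elimination); the dione is symmetric, so only one product is possible.

Step 5
Reactants: 6 3-bromo-2-methoxycyclohex-2-en-1-one
Product: 9 3-bromo-2-methoxyphenol, via 6-bromo enone 7 (not isolated), via 2,5-dienone tautomer 8 (not isolated)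
Conditions: CuBr2 (2.0 equiv), LiBr, MeCN, reflux
Reagents that add atoms: none
Why: Bromination–dehydrobromination aromatisation of a cyclohexenone, in which CuBr2 brominates the α′-carbon through the enol, HBr is lost to the cross-conjugated dienone and this tautomerises to the phenol; bromination at the γ-carbon instead, or slight ring bromination of 9, would converge on the same phenol or on the step 6 product.

Step 6
Reactants: 9 3-bromo-2-methoxyphenol
Product: 10 3,4,6-tribromo-2-methoxyphenol
Conditions: Br2 (2.05 equiv), AcOH, 15 °C to rt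
Reagents that add atoms: bromine, BrBr
Why: Electrophilic aromatic bromination in which the free OH (reinforced by the ortho/para-directing 3-Br) sends the two bromines to C4 (para) and C6 (ortho), while C5 is meta to OH and ends up flanked by two bromines, so it stays unsubstituted.

Step 7
Reactants: 10 3,4,6-tribromo-2-methoxyphenol; 11 1-fluoro-2-nitrobenzene
Product: 12 1,2,5-tribromo-3-methoxy-4-(2-nitrophenoxy)benzene
Conditions: K2CO3, DMF, 100 °C
Reagents that add atoms: none
Why: SNAr in which the phenoxide displaces fluoride activated by the ortho-nitro group through a Meisenheimer intermediate; the unactivated aryl bromides do not react.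

Step 8
Reactants: 12 1,2,5-tribromo-3-methoxy-4-(2-nitrophenoxy)benzene
Product: 13 2-(3,4,6-tribromo-2-methoxyphenoxy)aniline
Conditions: Fe powder, NH4Cl, EtOH/H2O (4:1), 80 °C
Reagents that add atoms: none
Why: Béchamp-type iron reduction of the nitro group under near-neutral conditions, which leaves aryl bromides and the diaryl ether untouched.

Step 9
Reactants: 13 2-(3,4,6-tribromo-2-methoxyphenoxy)aniline
Product: 15 1,2,5-tribromo-4-(2-bromophenoxy)-3-methoxybenzene, via arenediazonium bromide 14 (not isolated)
Conditions: NaNO2, 48% aq. HBr, MeCN, 0 °C; then CuBr, 48% aq. HBr, 0 to 70 °C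
Reagents that add atoms: hydrobromic acid, Br; CuBr (bromine-transfer agent), [Cu]Br
Why: Sandmeyer bromination (diazotisation, then CuBr-mediated bromodediazoniation); both ring-A positions ortho to the ether oxygen are substituted, which blocks Pschorr-type closure to a dibenzofuran.

Step 10
Reactants: 15 1,2,5-tribromo-4-(2-bromophenoxy)-3-methoxybenzene
Product: 17 2,3,5-tribromo-6-(2-bromophenoxy)phenol (target), via aryloxydibromoborane 16 (not isolated)
Conditions: BBr3 (3 equiv), CH2Cl2, −78 °C to rt; then H2O
Reagents that add atoms: none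
Why: Lewis-acid O-demethylation of an aryl methyl ether, in which BBr3 coordinates the methoxy oxygen and bromide removes the methyl group by SN2; the diaryl ether has no sp3 carbon to attack and survives.

**Compound list**
1 | methyl 4-methoxy-3-oxobutanoate | COCC(=O)CC(=O)OC | starting material
2 | methyl acrylate | C=CC(=O)OC | starting material
3 | dimethyl 2-(2-methoxyacetyl)pentanedioate (racemic) | COCC(=O)C(CCC(=O)OC)C(=O)OC | intermediate
4 | methyl 6-methoxy-5-oxohexanoate | COCC(=O)CCCC(=O)OC | intermediate
5 | 2-methoxycyclohexane-1,3-dione | COC1C(=O)CCCC1=O | intermediate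
6 | 3-bromo-2-methoxycyclohex-2-en-1-one | COC1=C(Br)CCCC1=O | intermediate
7 | 3,6-dibromo-2-methoxycyclohex-2-en-1-one (racemic) | COC1=C(Br)CCC(Br)C1=O | intermediate (not isolated)
8 | 3-bromo-2-methoxycyclohexa-2,5-dien-1-one | COC1=C(Br)CC=CC1=O | intermediate (not isolated)
9 | 3-bromo-2-methoxyphenol | COc1c(O)cccc1Br | intermediate
10 | 3,4,6-tribromo-2-methoxyphenol | COc1c(O)c(Br)cc(Br)c1Br | intermediate
11 | 1-fluoro-2-nitrobenzene | O=[N+]([O-])c1ccccc1F | starting material
12 | 1,2,5-tribromo-3-methoxy-4-(2-nitrophenoxy)benzene | COc1c(Br)c(Br)cc(Br)c1Oc1ccccc1[N+](=O)[O-] | intermediate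
13 | 2-(3,4,6-tribromo-2-methoxyphenoxy)aniline | COc1c(Br)c(Br)cc(Br)c1Oc1ccccc1N | intermediate
14 | 2-(3,4,6-tribromo-2-methoxyphenoxy)benzenediazonium bromide | COc1c(Br)c(Br)cc(Br)c1Oc1ccccc1[N+]#N.[Br-] | intermediate (not isolated)
15 | 1,2,5-tribromo-4-(2-bromophenoxy)-3-methoxybenzene | COc1c(Br)c(Br)cc(Br)c1Oc1ccccc1Br | intermediate
16 | dibromo[2,3,5-tribromo-6-(2-bromophenoxy)phenoxy]borane | BrB(Br)Oc1c(Br)c(Br)cc(Br)c1Oc1ccccc1Br | intermediate (not isolated)
17 | 2,3,5-tribromo-6-(2-bromophenoxy)phenol (achiral) | Oc1c(Br)c(Br)cc(Br)c1Oc1ccccc1Br | target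

**Step count and risks**
Total steps: 10. Longest linear sequence: 10 steps (1 and 2 to 17); 11 enters at step 7 as a purchased fragment.

The three steps most likely to fail are 5, 7 and 9.

Step 5 (aromatisation): the electron-rich phenol 9 can be ring-brominated by CuBr2 before 6 is consumed, and the enol ether may not tolerate hot HBr. The fallback sets out from 6 and replaces halogenation by a selenoxide elimination. Deprotonation at C6 with LiN(iPr)2 (THF, −78 °C) and trapping with PhSeCl gives 3-bromo-2-methoxy-6-(phenylselanyl)cyclohex-2-en-1-one F1. Oxidation with H2O2 and pyridine (CH2Cl2, 0 °C) gives 3-bromo-2-methoxy-6-(phenylseleninyl)cyclohex-2-en-1-one F2. Its syn-elimination at room temperature comes back to the route at dienone 8, which tautomerises to 9.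

Step 7 (SNAr): the phenoxide of 10 is flanked by OMe and Br and carries three bromines, so it is a hindered, weak nucleophile. The fallback sets out from 10 and delivers the 2-bromophenyl group directly with a diaryliodonium salt, coming back to the route at 15 and making steps 8 and 9 unnecessary. 1-Bromo-2-iodobenzene is oxidised with mCPBA and TsOH·H2O in MeCN to 1-bromo-2-[hydroxy(tosyloxy)iodo]benzene F3. Adding 1,3,5-trimethoxybenzene to the same flask gives (2-bromophenyl)(2,4,6-trimethoxyphenyl)iodonium 4-methylbenzenesulfonate F4. Heating 10 with F4 and K2CO3 in MeCN at 60 °C transfers the 2-bromophenyl group to oxygen (the trimethoxyphenyl group is the non-transferred ligand) and gives 15.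

Step 9 (Sandmeyer): the amine 13 is weakly basic and poorly soluble, and aryl-radical side reactions (reduction, phenol formation) can erode the yield. The fallback sets out from 10 and brings the ring-B bromine in with the electrophile, so that nitrogen only has to be removed; it comes back to the route at 15. SNAr of 10 on 2-bromo-1-fluoro-4-nitrobenzene (K2CO3, DMF, 90 °C) gives 1,2,5-tribromo-4-(2-bromo-4-nitrophenoxy)-3-methoxybenzene F5. Reduction with Fe powder and NH4Cl (EtOH/H2O, 80 °C) gives 3-bromo-4-(3,4,6-tribromo-2-methoxyphenoxy)aniline F6. Diazotisation (NaNO2, H2SO4, AcOH, 0 °C) gives 3-bromo-4-(3,4,6-tribromo-2-methoxyphenoxy)benzenediazonium hydrogensulfate F7, which is reduced in the same flask with H3PO2 (0 °C to rt) to 15.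

**Further compounds**
F1 | step 5 | 3-bromo-2-methoxy-6-(phenylselanyl)cyclohex-2-en-1-one | COC1=C(Br)CCC([Se]c2ccccc2)C1=O
F2 | step 5 | 3-bromo-2-methoxy-6-(phenylseleninyl)cyclohex-2-en-1-one | COC1=C(Br)CCC([Se](=O)c2ccccc2)C1=O
F3 | step 7 | 1-bromo-2-[hydroxy(tosyloxy)iodo]benzene | Cc1ccc(cc1)S(=O)(=O)OI(O)c1ccccc1Br
F4 | step 7 | (2-bromophenyl)(2,4,6-trimethoxyphenyl)iodonium 4-methylbenzenesulfonate | COc1cc(OC)c([I+]c2ccccc2Br)c(OC)c1.Cc1ccc(cc1)S(=O)(=O)[O-]
F5 | step 9 | 1,2,5-tribromo-4-(2-bromo-4-nitrophenoxy)-3-methoxybenzene | COc1c(Br)c(Br)cc(Br)c1Oc1ccc(cc1Br)[N+](=O)[O-]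
F6 | step 9 | 3-bromo-4-(3,4,6-tribromo-2-methoxyphenoxy)aniline | COc1c(Br)c(Br)cc(Br)c1Oc1ccc(N)cc1Br
F7 | step 9 | 3-bromo-4-(3,4,6-tribromo-2-methoxyphenoxy)benzenediazonium hydrogensulfate | COc1c(Br)c(Br)cc(Br)c1Oc1ccc(cc1Br)[N+]#N.OS(=O)(=O)[O-]
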